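Chromene locants (O1, C2, C3, C4, C4a, C5–C8, C8a) are used for the corresponding atoms of every intermediate. Cα and Cβ are the bridge carbons, Cα on C5. Ring A is the benzo ring of the chromene and ring B the hydroxyphenyl ring.

## Analysis of the target

Target 14 is a 2,2-dimethyl-2H-chromene (O1, quaternary C2, C3=C4, ring A = C4a–C8a) with a 3-methylbut-2-enyl (prenyl) ether on O7 and, on C5, a Cα–Cβ bridge to the para-hydroxyphenyl ring B. It is a prenylated bibenzyl. It has no stereocentre and no alkene with a geometry to set, so the whole problem is regiochemistry and chemoselectivity. Ring A is a 1,2,3,5-tetrasubstituted benzene: oxygen on C8a, carbon (C4) on C4a, carbon (Cα) on C5, oxygen on C7, with C6 and C8 free. Building it by substitution of a 5-alkylresorcinol would mean choosing between two equivalent phenols and three nucleophilic ring positions. The three oxygens end in three different states: O1 in the pyran ring, O7 as an allylic ether, and the ring B hydroxyl free. The sensitive groups are the aryl prenyl ether (ionised by acid, rearranged by heat, reduced by hydrogenation), the electron-rich C3=C4 bond and the free phenol. The last steps therefore cannot use hydrogenolysis, strong Lewis acids or strong heating. The strategy rests on one feature: C4a, which carries C4, lies between oxygen-bearing C8a and chain-bearing C5, with the second oxygen meta on C7 (the orsellinate pattern). Ring A therefore maps onto a 4-acyl-5-alkylcyclohexane-1,3-dione in which only the C8a oxygen is 1,3 to the acyl carbonyl C4, so O1 and O7 are already different before ring A is aromatic.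

## Retrosynthetic reasoning

**C3=C4.** The ring alkene of 14 is taken back to the C4 carbinol of chromanol 13 (dehydration) and then to the C4 ketone of chromanone 12 (hydride reduction). C2 is quaternary, so elimination can only run towards C3. The C4 cation is stabilised by O1 and O7, so the forward dehydration needs only a trace of acid. The gain is a carbonyl at C4, which is used three more times below.

**O7–prenyl.** Cutting the O7–CH2 bond of 12 gives diphenol 11 and a prenyl halide. The forward alkylation must pick O7 over the ring B hydroxyl. The C4 carbonyl is para to O7 and makes that hydroxyl a vinylogous acid, so a weak base should ionise it alone. The prenyl group is introduced only after ring A is aromatic, because an allylic ether would not survive the dehydrogenation.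

**Aromatic ring A.** Diphenol 11 is taken back to dione 10, its dihydro form with C5–C6 saturated and C7 as a ketone. This turns ring A into a ring that carbonyl condensations can build. The forward step is a single dehydrogenation driven by aromatisation, run while the molecule holds no alkene or allyl ether.

**Ring A and the pyranone.** Three bonds of 10 are cut in sequence:
- O1–C2 (retro-oxa-Michael) gives triketone 9.
- C7–C8 (retro-Claisen) gives keto ester 8.
- C4a–C5 (retro-Michael) gives enoate 4 and diketone 7.

Each of these bonds lies α or β to a carbonyl, so one base can form the two C–C bonds and an acid quench the C–O bond. The cut falls in the middle of ring A and is convergent: 4 carries ring B, the bridge and C5–C7, and 7 carries C8, C8a, C4a, C4, C3, C2 and the methyls. The C8–C8a bond is already present in 7 as the CH3–CO bond of its acetyl group. The forward reaction must alkylate 7 on its central carbon, close ring A through the acetyl methyl and not through the enone arm, and close the pyranone through the C8a oxygen. The last point is fixed by ring size, since the C7 oxygen cannot reach C2 in a six-membered ring.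

**Enoate 4.** The alkene of 4 is cut by a Wittig disconnection into aldehyde 2 and stabilised ylide 3, and 2 comes from ester 1 by partial reduction. The phenol is carried free: every later step tolerates a phenol or phenoxide, and a group robust enough for hot alkoxide, hot palladium and hydride would be hard to remove at the end without harming the prenyl ether and the chromene.

**Diketone 7.** The C4a–C8a bond of 7 is a Claisen bond between the acetyl-methyl enolate of enone 5 and ester 6.

## Alternatives that were turned down

Alternative 1: directed C–H carbonylation on an aromatic ring A.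
- Disconnection: the C4a–C4 bond, made on an intact ring A with a hydroxyl on Cβ as an internal directing group.
- Forward key step: carbinol A2 (racemic 4-{2-[3,5-bis(benzyloxy)phenyl]-1-hydroxyethyl}phenyl pivalate) with Pd(OAc)2, CO and an oxidant. The alkoxide holds divalent palladium next to the ortho C–H of ring A; palladation, CO insertion and C–O reductive elimination should give the six-membered lactone A1 (racemic 6,8-bis(benzyloxy)-3-[4-(pivaloyloxy)phenyl]isochroman-1-one).
- For: ring A is aromatic from the start, so no dehydrogenation is needed. The two ortho C–H bonds are equivalent by symmetry, so C4a is chosen automatically. On these two points it is stronger than the chosen route.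
- Against: the lactone C–O bond and the Cβ stereocentre are scaffolding that must be removed again. C4 arrives as a carboxyl, so C3, C2 and both methyls are still missing and the oxidation level must be lowered. The benzyl ethers must be removed before any alkene exists. A secondary benzylic alcohol is prone to oxidation to the ketone under divalent palladium and oxidant. The C–H bond is flanked by a benzyloxy group and the chain.
- Comparison: about a dozen steps and three protecting groups, against eight steps and none. The chosen route gives up the preformed arene and in exchange makes three bonds and two rings in one flask.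

Alternative 2: three-component Catellani reaction.
- Disconnection: C5–Cα and C4a–C4 together, on an aromatic ring A.
- Forward key step: aryl iodide A4 (1-iodo-2,4-bis(methoxymethoxy)benzene, iodine on C4a), bromide A5 (4-(2-bromoethyl)phenyl pivalate) and alkene A6 (2-methylbut-3-en-2-ol) with Pd(OAc)2, P(2-furyl)3, norbornene and K2CO3. Ortho C–H alkylation through the norbornene palladacycle forms C5–Cα, and a terminating Heck reaction forms C4a–C4. The product is the open-chain allylic alcohol A3 ((E)-4-{2,4-bis(methoxymethoxy)-6-[2-(4-pivaloyloxyphenyl)ethyl]phenyl}-2-methylbut-3-en-2-ol).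
- For: it is highly convergent; one catalytic step loads both carbon substituents and every carbon of the pyran ring. Acid would then remove the acetals and close the chromene through the only ortho oxygen. The pivalate keeps the ring B phenol apart from O7 with certainty. On convergence and on this O7/ring B differentiation it is as strong as or stronger than the chosen route, and its step count is similar.
- Against: a homobenzylic bromide can lose HBr to a styrene under hot carbonate. The reaction depends on a delicate balance of four partners on an electron-rich iodide. Three protecting groups are needed.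
- Comparison: the chosen route offers no protecting groups, commodity reagents, simple scale-up, and a substitution pattern fixed by connectivity and not by the order of events in a catalytic cycle.

Alternative 3: one-carbon ring expansion.
- Disconnection: C4 is removed from between C3 and C4a, leaving a five-membered ring.
- Forward key step: benzofuranone A8 (2,2-dimethyl-6-(3-methylbut-2-enyloxy)-4-{2-[4-(tert-butyldimethylsilyloxy)phenyl]ethyl}benzofuran-3(2H)-one) with Me3SiCHN2 and Sc(OTf)3. Addition to the ketone, 1,2-shift of the ring A carbon with loss of N2, and desilylation should give chroman-3-one A7 (2,2-dimethyl-7-(3-methylbut-2-enyloxy)-5-{2-[4-(tert-butyldimethylsilyloxy)phenyl]ethyl}chroman-3-one).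
- For: the arene and all substituents are in place, and the step is a late, short skeletal edit.
- Against: it adds one carbon only, so the ring A regiochemistry must be solved beforehand in making A8. The ketone sits between a quaternary carbon and a peri substituent. Aryl migration must beat migration of the quaternary carbon and epoxide formation. The Lewis acid threatens the prenyl ether. A7 still needs reduction and a non-benzylic dehydration to reach the chromene.
- Comparison: it is weaker on every count except that it avoids a dehydrogenation.

Key step: step 4

Remark: 8, 9 and 10 are written as keto tautomers; in the flask they will be largely enols or sodium enolates, and 8 and 9 will be diastereomer mixtures. This is of no consequence, because the target is achiral.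

## Route

Step 1
Reactants: 1 methyl 3-(4-hydroxyphenyl)propanoate
Product: 2 3-(4-hydroxyphenyl)propanal
Conditions: i-Bu2AlH (2.2 equiv), CH2Cl2, −78 °C; MeOH, then aq. potassium sodium tartrate
Reagents that add atoms: none
Why: Partial hydride reduction of an ester: the first equivalent of i-Bu2AlH is taken up by the phenol, the second adds to the ester, and the aluminium hemiacetal is stable at −78 °C, so the aldehyde should be released only on quenching.

Step 2
Reactants: 2 3-(4-hydroxyphenyl)propanal; 3 ethyl (triphenylphosphoranylidene)acetate
Product: 4 ethyl (E)-5-(4-hydroxyphenyl)pent-2-enoate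
Conditions: 3 (1.1 equiv), CH2Cl2, 25 °C
Reagents that add atoms: none
Why: Wittig olefination with a stabilised ylide, which is too weakly basic to be quenched by the phenol and should give the E-enoate; the alkene geometry is lost again in step 4.

Step 3
Reactants: 5 4-methylpent-3-en-2-one; 6 ethyl acetate
Product: 7 6-methylhept-5-ene-2,4-dione
Conditions: LiN(i-Pr)2 (2.0 equiv), 5 (2.0 equiv), THF, −78 °C; 6 (1.0 equiv), −78 → 0 °C; cold 1 M HCl to pH 5
Reagents that add atoms: none
Why: Crossed Claisen acylation: kinetic deprotonation of the enone at its acetyl methyl gives the cross-conjugated lithium enolate, which is acylated on carbon by the ester. The second equivalent of enolate acts as the base that stores the product as its diketonate, and the mild quench avoids acid cyclisation of 7.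

Step 4
Reactants: 4 ethyl (E)-5-(4-hydroxyphenyl)pent-2-enoate; 7 6-methylhept-5-ene-2,4-dione
Product: 10 racemic 5-[2-(4-hydroxyphenyl)ethyl]-2,2-dimethyl-2,3,5,6-tetrahydro-4H-chromene-4,7(8H)-dione, via Michael adduct 8 (not isolated), via triketone 9 (not isolated)
Conditions: NaOEt (2.5 equiv), EtOH, reflux; then 2 M HCl to pH 1, EtOH–H2O, 60 °C
Reagents that add atoms: none
Why: One equivalent of ethoxide is spent on the ring B phenol, which then stays inert as its phenoxide; the rest converts 7 into its diketonate, whose central carbon adds to the β-carbon of 4 to form C4a–C5 and give 8. In 8 the acetyl methyl is enolised reversibly and its carbon attacks the ester carbonyl in a 6-(enolendo)-exo-trig Claisen closure that forms C7–C8 and ring A; loss of ethoxide and deprotonation of the acidic triketone 9 should pull the earlier equilibria forward. The closest known reaction type is the Michael–Claisen annulation of acetoacetates with crotonates that gives dihydroorsellinates, here with a 1,3-diketone as donor. On acidification the enol oxygen on C8a adds to the protonated β,β-dimethyl enone in a 6-endo-trig oxa-Michael closure (O1–C2) that forms the pyranone of 10. C5 is the only stereocentre of 10; nothing controls it, so 10 is racemic, and step 5 removes it. Three selectivities are needed: the diketonate must react on carbon, which the reversibility of the addition and the stability of the C-adduct should secure; ring A must close through the acetyl methyl, which is favoured because the γ-methyl carbons of the enone arm could only close an eight-membered ring and the α-carbon C3 of its extended dienolate, which could close a six-membered ring, is a hindered secondary carbon while the acetyl carbon is primary; and the pyranone must close on the C8a oxygen, which is certain because the C7 oxygen is not 1,3 to the acyl group.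

Step 5
Reactants: 10 racemic 5-[2-(4-hydroxyphenyl)ethyl]-2,2-dimethyl-2,3,5,6-tetrahydro-4H-chromene-4,7(8H)-dione
Product: 11 7-hydroxy-5-[2-(4-hydroxyphenyl)ethyl]-2,2-dimethyl-2,3-dihydro-4H-chromen-4-one
Conditions: 10% Pd/C, p-cymene, reflux (ca. 175 °C), Ar stream
Reagents that add atoms: none
Why: Catalytic dehydrogenation of a cyclohexenone to a phenol: loss of H2 across C5–C6 gives a dienone that tautomerises at once to the 7-hydroxy arene, and aromatisation together with removal of H2 in the gas stream should make it irreversible. The substrate holds no alkene or allyl ether at this stage.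

Step 6
Reactants: 11 7-hydroxy-5-[2-(4-hydroxyphenyl)ethyl]-2,2-dimethyl-2,3-dihydro-4H-chromen-4-one
Product: 12 5-[2-(4-hydroxyphenyl)ethyl]-2,2-dimethyl-7-[(3-methylbut-2-en-1-yl)oxy]-2,3-dihydro-4H-chromen-4-one
Conditions: 1-bromo-3-methylbut-2-ene (1.05 equiv), KHCO3 (1.5 equiv), DMF, 40 °C
Reagents that add atoms: 1-bromo-3-methylbut-2-ene, CC(C)=CCBr
Why: Williamson ether synthesis under acidity control: the 7-OH is para to the C4 carbonyl and is expected to be two to three pKa units more acidic than the alkylphenol of ring B, so hydrogencarbonate should ionise only this hydroxyl, which the allylic bromide then alkylates on oxygen by SN2.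

Step 7
Reactants: 12 5-[2-(4-hydroxyphenyl)ethyl]-2,2-dimethyl-7-[(3-methylbut-2-en-1-yl)oxy]-2,3-dihydro-4H-chromen-4-one
Product: 13 racemic 5-[2-(4-hydroxyphenyl)ethyl]-2,2-dimethyl-7-[(3-methylbut-2-en-1-yl)oxy]-3,4-dihydro-2H-chromen-4-ol
Conditions: LiAlH4 (2.0 equiv), THF, 0 → 25 °C; aq. potassium sodium tartrate
Reagents that add atoms: none
Why: Hydride reduction of the electron-rich aryl ketone; the phenol only consumes one hydride, and the prenyl ether and its alkene are inert. The C4 carbinol is formed racemic, which does not matter because step 8 removes it.

Step 8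
Reactants: 13 racemic 5-[2-(4-hydroxyphenyl)ethyl]-2,2-dimethyl-7-[(3-methylbut-2-en-1-yl)oxy]-3,4-dihydro-2H-chromen-4-ol
Product: 14 4-(2-{2,2-dimethyl-7-[(3-methylbut-2-en-1-yl)oxy]-2H-chromen-5-yl}ethyl)phenol
Conditions: p-TsOH·H2O (5 mol%), toluene, 4 Å molecular sieves, 25–40 °C
Reagents that add atoms: none
Why: Acid-catalysed E1 dehydration: the C4 cation is benzylic and stabilised by O1 (ortho) and O7 (para), so ionisation should need only a trace of acid near room temperature. Loss of a C3 proton gives the conjugated C3=C4 bond, and C2 is quaternary, so no regioisomer can form.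

## Compound list

1 | methyl 3-(4-hydroxyphenyl)propanoate | COC(=O)CCc1ccc(O)cc1 | starting material
2 | 3-(4-hydroxyphenyl)propanal | O=CCCc1ccc(O)cc1 | intermediate
3 | ethyl (triphenylphosphoranylidene)acetate | CCOC(=O)C=P(c1ccccc1)(c1ccccc1)c1ccccc1 | starting material
4 | ethyl (E)-5-(4-hydroxyphenyl)pent-2-enoate | CCOC(=O)/C=C/CCc1ccc(O)cc1 | intermediate
5 | 4-methylpent-3-en-2-one | CC(=O)C=C(C)C | starting material
6 | ethyl acetate | CCOC(C)=O | starting material
7 | 6-methylhept-5-ene-2,4-dione | CC(=O)CC(=O)C=C(C)C | intermediate
8 | ethyl 4-acetyl-3-[2-(4-hydroxyphenyl)ethyl]-7-methyl-5-oxooct-6-enoate (Michael adduct, racemic diastereomer mixture, not isolated) | CCOC(=O)CC(CCc1ccc(O)cc1)C(C(C)=O)C(=O)C=C(C)C | intermediate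
9 | 5-[2-(4-hydroxyphenyl)ethyl]-4-(3-methylbut-2-enoyl)cyclohexane-1,3-dione (racemic, formed as its sodium enolate, not isolated) | CC(C)=CC(=O)C1C(CCc2ccc(O)cc2)CC(=O)CC1=O | intermediate
10 | racemic 5-[2-(4-hydroxyphenyl)ethyl]-2,2-dimethyl-2,3,5,6-tetrahydro-4H-chromene-4,7(8H)-dione | O=C1CC(CCc2ccc(O)cc2)C2=C(C1)OC(C)(C)CC2=O | intermediate
11 | 7-hydroxy-5-[2-(4-hydroxyphenyl)ethyl]-2,2-dimethyl-2,3-dihydro-4H-chromen-4-one | O=C1CC(C)(C)Oc2cc(O)cc(CCc3ccc(O)cc3)c12 | intermediate
12 | 5-[2-(4-hydroxyphenyl)ethyl]-2,2-dimethyl-7-[(3-methylbut-2-en-1-yl)oxy]-2,3-dihydro-4H-chromen-4-one | CC(C)=CCOc1cc(CCc2ccc(O)cc2)c2c(c1)OC(C)(C)CC2=O | intermediate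
13 | racemic 5-[2-(4-hydroxyphenyl)ethyl]-2,2-dimethyl-7-[(3-methylbut-2-en-1-yl)oxy]-3,4-dihydro-2H-chromen-4-ol | CC(C)=CCOc1cc(CCc2ccc(O)cc2)c2c(c1)OC(C)(C)CC2O | intermediate
14 | 4-(2-{2,2-dimethyl-7-[(3-methylbut-2-en-1-yl)oxy]-2H-chromen-5-yl}ethyl)phenol | CC(C)=CCOc1cc(CCc2ccc(O)cc2)c2c(c1)OC(C)(C)C=C2 | target

## Step count and risk

Total step count: 8. Longest linear sequence: 7 steps (1, 2, 4, 5, 6, 7, 8); step 3 is a one-step side branch.

**Step 4 (key step).** Three things may go wrong.
- Addition of a stabilised diketonate to a β-alkyl enoate is slow and reversible, so retro-Michael and ethoxide deacylation of the adduct 8 can compete with ring closure.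
- Ring closure may run through the α-carbon of the enone-arm dienolate, which also gives a six-membered ring.
- The acid-induced closure of the pyranone may stop short.

The fallback sets out from 4 and uses the symmetrical donor pentane-2,4-dione, which has no enone arm. With NaOEt in EtOH it should give 4-acetyl-5-[2-(4-hydroxyphenyl)ethyl]cyclohexane-1,3-dione F1. Dehydrogenation over Pd/C gives 1-{2,4-dihydroxy-6-[2-(4-hydroxyphenyl)ethyl]phenyl}ethan-1-one F2. A Kabbe condensation with acetone and pyrrolidine (enamine aldol, dehydration, oxa-Michael through the only ortho hydroxyl) then builds the pyranone on the arene. The route is rejoined at 11.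

**Step 3.** Proton exchange between the kinetic enolate and the product, γ-deprotonation with self-condensation, or double acylation may erode the crossed Claisen. The fallback does not use 5 and 6 but sets out from commercial pentane-2,4-dione and acetone. The dianion of the dione (NaH, then n-BuLi, THF, 0 °C) adds through its terminal carbon to acetone and gives 6-hydroxy-6-methylheptane-2,4-dione F3. Catalytic p-TsOH in toluene dehydrates and cyclises it to 2,2,6-trimethyl-2,3-dihydro-4H-pyran-4-one F4. F4 is charged to step 4 in place of 7: ethoxide deprotonates its C3, and E1cB loss of the ring oxygen as a vinylogous carboxylate gives the sodium enolate of 7 in the flask. The route is rejoined at 7.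

**Step 5.** The hydrogen set free may be redistributed on the catalyst (reduction or hydrogenolysis of the C7 or C4 carbonyl, disproportionation), or the long heating may degrade the phenol. The fallback sets out from 10 and replaces dehydrogenation by halogenation and elimination. CuBr2 (2.0 equiv, EtOAc–CHCl3, reflux), a reagent that brominates enolisable ketones in preference to phenol rings, should give racemic 8-bromo-5-[2-(4-hydroxyphenyl)ethyl]-2,2-dimethyl-2,3,5,6-tetrahydro-4H-chromene-4,7(8H)-dione F5. LiBr and Li2CO3 in DMF at 100 °C then remove HBr by 1,4-elimination through the C6 enol, with aromatisation as the driving force. The route is rejoined at 11.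

**Step 6.** Chemoselectivity between the two phenoxides may be incomplete (double alkylation), or C-prenylation at C8 or C6 may occur. The fallback sets out from 11 and masks ring B.
- Ac2O in pyridine gives 4-{2-[7-(acetyloxy)-2,2-dimethyl-4-oxo-3,4-dihydro-2H-chromen-5-yl]ethyl}phenyl acetate F6.
- PhSH with imidazole in NMP at 0 °C removes the more electrophilic 7-acetate, whose phenoxide is the better leaving group, and gives 4-[2-(7-hydroxy-2,2-dimethyl-4-oxo-3,4-dihydro-2H-chromen-5-yl)ethyl]phenyl acetate F7.
- 1-Bromo-3-methylbut-2-ene with K2CO3 in acetone gives 4-(2-{2,2-dimethyl-7-[(3-methylbut-2-en-1-yl)oxy]-4-oxo-3,4-dihydro-2H-chromen-5-yl}ethyl)phenyl acetate F8.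
- LiAlH4 reduces C4 and cleaves the aryl acetate in the same operation.

The route is rejoined at 13.

**Step 8.** Acid may ionise the allylic aryl ether (loss or migration of the prenyl group), or the C4 cation may be trapped by a phenol or by the product alkene instead of losing a proton. The fallback sets out from 12 and avoids acid and the cation altogether. TsNHNH2 in EtOH with a trace of AcOH gives N'-{5-[2-(4-hydroxyphenyl)ethyl]-2,2-dimethyl-7-[(3-methylbut-2-en-1-yl)oxy]-2,3-dihydro-4H-chromen-4-ylidene}-4-methylbenzenesulfonohydrazide F9. A Shapiro reaction (LiN(i-Pr)2, 3.5 equiv, THF, −78 → 25 °C; H2O) deprotonates the phenol, N–H and C3, expels sulfinate and N2, and protonates the C4 vinyllithium. The route is rejoined at 14.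

## Further compounds

F1 | step 4 | racemic 4-acetyl-5-[2-(4-hydroxyphenyl)ethyl]cyclohexane-1,3-dione | CC(=O)C1C(CCc2ccc(O)cc2)CC(=O)CC1=O
F2 | step 4 | 1-{2,4-dihydroxy-6-[2-(4-hydroxyphenyl)ethyl]phenyl}ethan-1-one | CC(=O)c1c(O)cc(O)cc1CCc1ccc(O)cc1
F3 | step 3 | 6-hydroxy-6-methylheptane-2,4-dione | CC(=O)CC(=O)CC(C)(C)O
F4 | step 3 | 2,2,6-trimethyl-2,3-dihydro-4H-pyran-4-one | CC1=CC(=O)CC(C)(C)O1
F5 | step 5 | racemic 8-bromo-5-[2-(4-hydroxyphenyl)ethyl]-2,2-dimethyl-2,3,5,6-tetrahydro-4H-chromene-4,7(8H)-dione | O=C1CC(CCc2ccc(O)cc2)C2=C(C1Br)OC(C)(C)CC2=O
F6 | step 6 | 4-{2-[7-(acetyloxy)-2,2-dimethyl-4-oxo-3,4-dihydro-2H-chromen-5-yl]ethyl}phenyl acetate | CC(=O)Oc1ccc(CCc2cc(OC(C)=O)cc3c2C(=O)CC(C)(C)O3)cc1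
F7 | step 6 | 4-[2-(7-hydroxy-2,2-dimethyl-4-oxo-3,4-dihydro-2H-chromen-5-yl)ethyl]phenyl acetate | CC(=O)Oc1ccc(CCc2cc(O)cc3c2C(=O)CC(C)(C)O3)cc1
F8 | step 6 | 4-(2-{2,2-dimethyl-7-[(3-methylbut-2-en-1-yl)oxy]-4-oxo-3,4-dihydro-2H-chromen-5-yl}ethyl)phenyl acetate | CC(=O)Oc1ccc(CCc2cc(OCC=C(C)C)cc3c2C(=O)CC(C)(C)O3)cc1
F9 | step 8 | N'-{5-[2-(4-hydroxyphenyl)ethyl]-2,2-dimethyl-7-[(3-methylbut-2-en-1-yl)oxy]-2,3-dihydro-4H-chromen-4-ylidene}-4-methylbenzenesulfonohydrazide | Cc1ccc(cc1)S(=O)(=O)NN=C1CC(C)(C)Oc2cc(OCC=C(C)C)cc(CCc3ccc(O)cc3)c12
A1 | alternative 1 | racemic 6,8-bis(benzyloxy)-3-[4-(pivaloyloxy)phenyl]isochroman-1-one | O=C1OC(c2ccc(OC(=O)C(C)(C)C)cc2)Cc2cc(OCc3ccccc3)cc(OCc3ccccc3)c21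
A2 | alternative 1 | racemic 4-{2-[3,5-bis(benzyloxy)phenyl]-1-hydroxyethyl}phenyl pivalate | CC(C)(C)C(=O)Oc1ccc(C(O)Cc2cc(OCc3ccccc3)cc(OCc3ccccc3)c2)cc1
A3 | alternative 2 | (E)-4-{2,4-bis(methoxymethoxy)-6-[2-(4-pivaloyloxyphenyl)ethyl]phenyl}-2-methylbut-3-en-2-ol | COCOc1cc(CCc2ccc(OC(=O)C(C)(C)C)cc2)c(/C=C/C(C)(C)O)c(OCOC)c1
A4 | alternative 2 | 1-iodo-2,4-bis(methoxymethoxy)benzene | COCOc1ccc(I)c(OCOC)c1
A5 | alternative 2 | 4-(2-bromoethyl)phenyl pivalate | CC(C)(C)C(=O)Oc1ccc(CCBr)cc1
A6 | alternative 2 | 2-methylbut-3-en-2-ol | C=CC(C)(C)O
A7 | alternative 3 | 2,2-dimethyl-7-(3-methylbut-2-enyloxy)-5-{2-[4-(tert-butyldimethylsilyloxy)phenyl]ethyl}chroman-3-one | CC(C)=CCOc1cc(CCc2ccc(O[Si](C)(C)C(C)(C)C)cc2)c2c(c1)OC(C)(C)C(=O)C2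
A8 | alternative 3 | 2,2-dimethyl-6-(3-methylbut-2-enyloxy)-4-{2-[4-(tert-butyldimethylsilyloxy)phenyl]ethyl}benzofuran-3(2H)-one | CC(C)=CCOc1cc(CCc2ccc(O[Si](C)(C)C(C)(C)C)cc2)c2c(c1)OC(C)(C)C2=O
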